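**Retrosynthetic overview**

- Feature: in the oxolane ring (O1, C2 aryl, C3 CH2OH, C4 aroyl, C5) C5 is a bare CH2 between O1 and C4, the α-carbon of the aryl ketone. It is a formaldehyde carbon sitting between an alkoxide oxygen and an enol carbon.
- End game: C3–CH2OH comes from a C3 ethyl ester by hydride reduction, and the C4 aryl ketone is restored by benzylic oxidation.
- Key disconnection C4–C5, which closes the only ring: the methoxymethyl acetal on the C2 oxygen gives the O1=C5H2 cation, and the enol silane of the ketone attacks it through C4.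
- Open-chain precursor: an anti β-(methoxymethoxy) γ-keto ester. C3–C4 and the C3 centre come from Fráter–Seebach alkylation of an (S)-β-hydroxy ester (C2 centre from asymmetric hydrogenation) with a 2-arylallyl bromide whose alkene is the masked ketone.
- The 2-arylallyl bromide comes from Suzuki coupling of the arylboronic acid with 2-bromoallyl alcohol, then bromination.

Key step: step 7

Assumption: (R)-BINAP–ruthenium hydrogenation of the 3,4,5-trimethoxybenzoylacetate is taken to give the (S)-carbinol, as with ethyl benzoylacetate; were the sense reversed, the (S)-ligand would be used.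

**Route**

Step 1
Reactants: 1 (3,4,5-trimethoxyphenyl)boronic acid; 2 2-bromoprop-2-en-1-ol
Product: 3 2-(3,4,5-trimethoxyphenyl)prop-2-en-1-ol
Conditions: Pd(PPh3)4 (3 mol %), K2CO3, DME/H2O, 80 °C
Reagents that add atoms: none
Why: Suzuki–Miyaura coupling of an arylboronic acid with a 2-bromoalkene keeps the alkene in place and tolerates the free allylic alcohol; no stereocentre is formed.

Step 2
Reactants: 3 2-(3,4,5-trimethoxyphenyl)prop-2-en-1-ol
Product: 4 5-(3-bromoprop-1-en-2-yl)-1,2,3-trimethoxybenzene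
Conditions: CBr4, PPh3, CH2Cl2, 0 °C
Reagents that add atoms: carbon tetrabromide, BrC(Br)(Br)Br
Why: Appel bromination converts the primary allylic alcohol to the bromide under neutral conditions that spare the acid-sensitive electron-rich styrene, and direct or allylically transposed substitution gives the same product because the allyl unit is symmetric.

Step 3
Reactants: 5 ethyl 3-oxo-3-(3,4,5-trimethoxyphenyl)propanoate
Product: 6 ethyl (3S)-3-hydroxy-3-(3,4,5-trimethoxyphenyl)propanoate
Conditions: H2 (50 atm), RuCl2[(R)-BINAP] (0.5 mol %), EtOH, 50 °C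
Reagents that add atoms: none
Why: Noyori asymmetric hydrogenation of a β-keto ester, in which the ester-chelated ketone is reduced on one face by the BINAP–ruthenium hydride; the (R)-ligand should set the (S)-carbinol, which becomes C2.

Step 4
Reactants: 6 ethyl (3S)-3-hydroxy-3-(3,4,5-trimethoxyphenyl)propanoate; 4 5-(3-bromoprop-1-en-2-yl)-1,2,3-trimethoxybenzene
Product: 7 ethyl (2R)-2-[(S)-hydroxy(3,4,5-trimethoxyphenyl)methyl]-4-(3,4,5-trimethoxyphenyl)pent-4-enoate (anti)
Conditions: LiN(i-Pr)2 (2.2 equiv), THF, −78 → −20 °C; then 4, DMPU, −78 → −20 °C; aq. NH4Cl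
Reagents that add atoms: none
Why: Fráter–Seebach alkylation, in which the lithium alkoxide–(Z)-enolate chelate is alkylated by the allylic bromide on the face away from the aryl group of the six-membered chelate, setting the α-centre (future C3) anti to the carbinol.

Step 5
Reactants: 7 ethyl (2R)-2-[(S)-hydroxy(3,4,5-trimethoxyphenyl)methyl]-4-(3,4,5-trimethoxyphenyl)pent-4-enoate; 8 chloromethyl methyl ether
Product: 9 ethyl (2R)-2-[(S)-(methoxymethoxy)(3,4,5-trimethoxyphenyl)methyl]-4-(3,4,5-trimethoxyphenyl)pent-4-enoate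
Conditions: i-Pr2NEt, Bu4NI (cat.), CH2Cl2, 0 °C → rt
Reagents that add atoms: none
Why: Williamson-type O-alkylation by the α-chloro ether under amine base installs the formaldehyde acetal whose CH2 becomes C5, and it masks the hydroxyl that would otherwise form a lactol with the ketone made in step 6; no stereocentre is touched.

Step 6
Reactants: 9 ethyl (2R)-2-[(S)-(methoxymethoxy)(3,4,5-trimethoxyphenyl)methyl]-4-(3,4,5-trimethoxyphenyl)pent-4-enoate
Product: 10 ethyl (2R)-2-[(S)-(methoxymethoxy)(3,4,5-trimethoxyphenyl)methyl]-4-oxo-4-(3,4,5-trimethoxyphenyl)butanoate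
Conditions: K2OsO4·2H2O (2 mol %), NaIO4 (4 equiv), 2,6-lutidine, dioxane/H2O, rt
Reagents that add atoms: sodium periodate, [Na+].[O-]I(=O)(=O)=O (terminal oxygen source; the oxygen is delivered to carbon by osmium tetroxide, O=[Os](=O)(=O)=O, formed from the osmate)
Why: Lemieux–Johnson cleavage (OsO4 dihydroxylation, periodate glycol fission, lutidine buffer) turns the 1,1-disubstituted styrene into the aryl ketone while acetal, ester and both stereocentres are left alone.

Step 7
Reactants: 10 ethyl (2R)-2-[(S)-(methoxymethoxy)(3,4,5-trimethoxyphenyl)methyl]-4-oxo-4-(3,4,5-trimethoxyphenyl)butanoate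
Product: 13 ethyl (2S,3R,4R)-4-(3,4,5-trimethoxybenzoyl)-2-(3,4,5-trimethoxyphenyl)oxolane-3-carboxylate (2,3-cis-3,4-trans), via (Z)-trimethylsilyl enol ether 11 (not isolated), via alkoxymethyl oxocarbenium triflate 12 (not isolated)
Conditions: i-Pr2NEt (1.3 equiv), TMSOTf (1.2 equiv), CH2Cl2, 0 °C; then TMSOTf (0.5 equiv), −78 → −30 °C; aq. NaHCO3; then DBU (0.2 equiv), CH2Cl2, rt
Reagents that add atoms: trimethylsilyl trifluoromethanesulfonate, C[Si](C)(C)OS(=O)(=O)C(F)(F)F (its silyl group and triflate are held only by intermediates 11 and 12; no atom of it remains in 13)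
Why: Soft enolisation by silyl triflate and amine turns the aryl ketone into its (Z)-enol silane 11, and the surplus TMSOTf then silylates the less hindered methoxy oxygen of the formaldehyde acetal, so that methoxytrimethylsilane leaves and the O1=C5H2 oxocarbenium ion 12 forms; C4 of the enol silane adds to C5 and the silyl group returns to triflate. This is an intramolecular Mukaiyama-type acetal alkylation run as a one-flask enol silane formation–acetal addition, its closest relatives being the aldol termination of Prins–pinacol sequences and the Lewis-acid rearrangement of cyclic enol acetals to 3-acyl oxolanes, and if the enol oxygen adds first, the seven-membered enol acetal should re-ionise to the same ion pair and end at 13. The oxolane ring closes in the 5-(enol-exo)-endo-trig mode, which is accepted for oxocarbenium electrophiles. C2 and C3 are carried over unchanged because the C2–O1 bond is never broken, so the anti chain becomes the 2,3-cis ring; the new C4 centre is set by allylic 1,3-strain in 11, where C3–H eclipses the siloxy-bearing alkene so that C5 bonds on the face that leaves the aroyl group trans to the C3 ester, and the closing DBU treatment places C4 under thermodynamic control with the same 3,4-trans preference, C4–H being the only proton acidic enough to exchange. The step needs C-alkylation at C4 to outrun three competing paths: attack of 12 on the electron-rich C2 aryl ring, heterolysis of the benzylic C2–O bond, and loss of the MeOCH2 unit from the other acetal oxygen. The first would be a strained 5-endo closure onto an arene, the second is held back at −78 °C because the acetal is the more basic and more easily ionised site, and the third is disfavoured because the hindered secondary benzylic oxygen steers silylation to the methoxy group, while the pre-formed enol silane sits within five atoms of the cation.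

Step 8
Reactants: 13 ethyl (2S,3R,4R)-4-(3,4,5-trimethoxybenzoyl)-2-(3,4,5-trimethoxyphenyl)oxolane-3-carboxylate
Product: 14 [(2S,3S,4R)-4-[hydroxy(3,4,5-trimethoxyphenyl)methyl]-2-(3,4,5-trimethoxyphenyl)oxolan-3-yl]methanol (both carbinol epimers)
Conditions: LiAlH4 (3 equiv), THF, 0 °C; aq. KNaC4H4O6 work-up
Reagents that add atoms: none
Why: Hydride reduction with LiAlH4 takes the ester to the primary alcohol and the ketone to the benzylic carbinol (its configuration is of no consequence), and hydride addition is faster than enolisation, so C4 is retained.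

Step 9
Reactants: 14 [(2S,3S,4R)-4-[hydroxy(3,4,5-trimethoxyphenyl)methyl]-2-(3,4,5-trimethoxyphenyl)oxolan-3-yl]methanol
Product: 15 [(3R,4S,5S)-4-(hydroxymethyl)-5-(3,4,5-trimethoxyphenyl)oxolan-3-yl](3,4,5-trimethoxyphenyl)methanone, the target (2S,3S,4R in the ring numbering used above)
Conditions: activated MnO2 (20 equiv), CH2Cl2, rt
Reagents that add atoms: none
Why: Manganese dioxide oxidation is selective for the aryl-activated secondary alcohol and leaves the primary aliphatic alcohol, under neutral conditions that do not enolise C4; the trans hydroxymethyl/aroyl pair cannot close to a hemiketal without a trans-fused bicycle, so the open hydroxy ketone should be obtained.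

**Compound list**

1 | (3,4,5-trimethoxyphenyl)boronic acid | OB(O)c1cc(OC)c(OC)c(OC)c1 | starting material
2 | 2-bromoprop-2-en-1-ol | OCC(Br)=C | starting material
3 | 2-(3,4,5-trimethoxyphenyl)prop-2-en-1-ol | OCC(=C)c1cc(OC)c(OC)c(OC)c1 | intermediate
4 | 5-(3-bromoprop-1-en-2-yl)-1,2,3-trimethoxybenzene | BrCC(=C)c1cc(OC)c(OC)c(OC)c1 | intermediate
5 | ethyl 3-oxo-3-(3,4,5-trimethoxyphenyl)propanoate | CCOC(=O)CC(=O)c1cc(OC)c(OC)c(OC)c1 | starting material
6 | ethyl (3S)-3-hydroxy-3-(3,4,5-trimethoxyphenyl)propanoate | O[C@H](c1cc(OC)c(OC)c(OC)c1)CC(=O)OCC | intermediate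
7 | ethyl (2R)-2-[(S)-hydroxy(3,4,5-trimethoxyphenyl)methyl]-4-(3,4,5-trimethoxyphenyl)pent-4-enoate | O[C@H](c1cc(OC)c(OC)c(OC)c1)[C@H](C(=O)OCC)CC(=C)c1cc(OC)c(OC)c(OC)c1 | intermediate
8 | chloromethyl methyl ether | COCCl | starting material
9 | ethyl (2R)-2-[(S)-(methoxymethoxy)(3,4,5-trimethoxyphenyl)methyl]-4-(3,4,5-trimethoxyphenyl)pent-4-enoate | COCO[C@H](c1cc(OC)c(OC)c(OC)c1)[C@H](C(=O)OCC)CC(=C)c1cc(OC)c(OC)c(OC)c1 | intermediate
10 | ethyl (2R)-2-[(S)-(methoxymethoxy)(3,4,5-trimethoxyphenyl)methyl]-4-oxo-4-(3,4,5-trimethoxyphenyl)butanoate | COCO[C@H](c1cc(OC)c(OC)c(OC)c1)[C@H](C(=O)OCC)CC(=O)c1cc(OC)c(OC)c(OC)c1 | intermediate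
11 | ethyl (2R,3Z)-2-[(S)-(methoxymethoxy)(3,4,5-trimethoxyphenyl)methyl]-4-(3,4,5-trimethoxyphenyl)-4-[(trimethylsilyl)oxy]but-3-enoate | COCO[C@H](c1cc(OC)c(OC)c(OC)c1)[C@H](C(=O)OCC)/C=C(\O[Si](C)(C)C)c1cc(OC)c(OC)c(OC)c1 | intermediate
12 | O-methylidene oxonium (O1=C5H2 oxocarbenium) triflate derived from 11 by loss of methoxide | C=[O+][C@H](c1cc(OC)c(OC)c(OC)c1)[C@H](C(=O)OCC)/C=C(\O[Si](C)(C)C)c1cc(OC)c(OC)c(OC)c1.[O-]S(=O)(=O)C(F)(F)F | intermediate
13 | ethyl (2S,3R,4R)-4-(3,4,5-trimethoxybenzoyl)-2-(3,4,5-trimethoxyphenyl)oxolane-3-carboxylate | O=C(c1cc(OC)c(OC)c(OC)c1)[C@H]2CO[C@H](c3cc(OC)c(OC)c(OC)c3)[C@@H]2C(=O)OCC | intermediate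
14 | [(2S,3S,4R)-4-[hydroxy(3,4,5-trimethoxyphenyl)methyl]-2-(3,4,5-trimethoxyphenyl)oxolan-3-yl]methanol, carbinol epimers | OC(c1cc(OC)c(OC)c(OC)c1)[C@H]2CO[C@H](c3cc(OC)c(OC)c(OC)c3)[C@@H]2CO | intermediate
15 | [(3R,4S,5S)-4-(hydroxymethyl)-5-(3,4,5-trimethoxyphenyl)oxolan-3-yl](3,4,5-trimethoxyphenyl)methanone | COc1cc(C(=O)[C@H]2CO[C@H](c3cc(OC)c(OC)c(OC)c3)[C@@H]2CO)cc(OC)c1OC | target

**Step count**

Total: 9 steps. Longest linear sequence: 8 steps (steps 1, 2, 4, 5, 6, 7, 8, 9 from boronic acid 1); 7 steps from keto ester 5.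

**Steps most likely to fail**

1. Step 7 (ring closure).
 - What may go wrong: the mixed acetal may ionise on the wrong oxygen, so that a methoxymethyl cation is transferred and the tether is lost. The benzylic C2–O bond may undergo heterolysis, with loss of the C2 configuration. Intermolecular arylation by the cation may be faster than the 5-endo C-alkylation.
 - Fallback: the cation is made by chelation-directed cleavage of a different acetal and is met by an isolated, more robust enol silane. It sets out from 7 and comes back at 13.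
 - 7 with 2-methoxyethoxymethyl chloride and i-Pr2NEt gives ethyl (2R)-2-[(S)-[(2-methoxyethoxy)methoxy](3,4,5-trimethoxyphenyl)methyl]-4-(3,4,5-trimethoxyphenyl)pent-4-enoate F1.
 - Osmium–periodate cleavage as in step 6 gives ethyl (2R)-2-[(S)-[(2-methoxyethoxy)methoxy](3,4,5-trimethoxyphenyl)methyl]-4-oxo-4-(3,4,5-trimethoxyphenyl)butanoate F2.
 - TBSOTf and Et3N give the isolated ethyl (2R,3Z)-4-[(tert-butyldimethylsilyl)oxy]-2-[(S)-[(2-methoxyethoxy)methoxy](3,4,5-trimethoxyphenyl)methyl]-4-(3,4,5-trimethoxyphenyl)but-3-enoate F3.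
 - TiCl4 in CH2Cl2 at −78 °C binds both oxygens of the methoxyethoxy arm and so can expel only that arm. It should release the C2–O–CH2 cation (or its chloromethyl ether) beside the enol silane and close the ring to 13, after which the DBU equilibration and steps 8 and 9 follow unchanged.

2. Step 4 (Fráter–Seebach alkylation).
 - What may go wrong: retro-aldol fragmentation of the benzylic alkoxide–enolate on warming, proton transfer or elimination with the activated allylic bromide, or erosion of the anti selectivity.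
 - Fallback: the C2–C3 bond and both centres are made instead by an auxiliary-controlled anti-aldol reaction. It sets out from 3 and comes back at 7.
 - Johnson–Claisen rearrangement of 3 with triethyl orthoacetate (cat. propionic acid, 140 °C) gives ethyl 4-(3,4,5-trimethoxyphenyl)pent-4-enoate F4.
 - LiOH gives 4-(3,4,5-trimethoxyphenyl)pent-4-enoic acid F5.
 - Pivaloyl chloride and Et3N, then the lithium salt of (S)-4-benzyloxazolidin-2-one, give (4S)-4-benzyl-3-[4-(3,4,5-trimethoxyphenyl)pent-4-enoyl]oxazolidin-2-one F6.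
 - MgCl2 (cat.), Et3N and TMSCl in EtOAc with 3,4,5-trimethoxybenzaldehyde (magnesium-catalysed anti-aldol of the chelated (Z)-enolate, aldehyde entering anti to the benzyl group) should give (4S)-4-benzyl-3-[(2R)-2-[(S)-(3,4,5-trimethoxyphenyl)(trimethylsilyloxy)methyl]-4-(3,4,5-trimethoxyphenyl)pent-4-enoyl]oxazolidin-2-one F7.
 - Acidic methanol frees (4S)-4-benzyl-3-[(2R)-2-[(S)-hydroxy(3,4,5-trimethoxyphenyl)methyl]-4-(3,4,5-trimethoxyphenyl)pent-4-enoyl]oxazolidin-2-one F8.
 - EtOMgBr in EtOH/CH2Cl2 at 0 °C exchanges the auxiliary for ethoxide and returns 7.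

3. Step 9 (selective oxidation).
 - What may go wrong: the heterogeneous oxidation may stall at the hindered benzylic carbinol, or it may lose chemoselectivity and attack the primary alcohol, followed by lactol or lactone formation.
 - Fallback: protect, oxidise, deprotect. It sets out from 14 and comes back at 15.
 - TBSCl and imidazole silylate only the primary hydroxyl to give (2S,3S,4R)-3-[(tert-butyldimethylsilyloxy)methyl]-4-[hydroxy(3,4,5-trimethoxyphenyl)methyl]-2-(3,4,5-trimethoxyphenyl)oxolane F9.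
 - Dess–Martin periodinane buffered with NaHCO3 gives (2S,3S,4R)-3-[(tert-butyldimethylsilyloxy)methyl]-4-(3,4,5-trimethoxybenzoyl)-2-(3,4,5-trimethoxyphenyl)oxolane F10.
 - HF·pyridine in THF removes the silyl group without enolising C4 and gives 15.

**Further compounds**

F1 | step 7 | ethyl (2R)-2-[(S)-[(2-methoxyethoxy)methoxy](3,4,5-trimethoxyphenyl)methyl]-4-(3,4,5-trimethoxyphenyl)pent-4-enoate | COCCOCO[C@H](c1cc(OC)c(OC)c(OC)c1)[C@H](C(=O)OCC)CC(=C)c1cc(OC)c(OC)c(OC)c1
F2 | step 7 | ethyl (2R)-2-[(S)-[(2-methoxyethoxy)methoxy](3,4,5-trimethoxyphenyl)methyl]-4-oxo-4-(3,4,5-trimethoxyphenyl)butanoate | COCCOCO[C@H](c1cc(OC)c(OC)c(OC)c1)[C@H](C(=O)OCC)CC(=O)c1cc(OC)c(OC)c(OC)c1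
F3 | step 7 | ethyl (2R,3Z)-4-[(tert-butyldimethylsilyl)oxy]-2-[(S)-[(2-methoxyethoxy)methoxy](3,4,5-trimethoxyphenyl)methyl]-4-(3,4,5-trimethoxyphenyl)but-3-enoate | COCCOCO[C@H](c1cc(OC)c(OC)c(OC)c1)[C@H](C(=O)OCC)/C=C(\O[Si](C)(C)C(C)(C)C)c1cc(OC)c(OC)c(OC)c1
F4 | step 4 | ethyl 4-(3,4,5-trimethoxyphenyl)pent-4-enoate | CCOC(=O)CCC(=C)c1cc(OC)c(OC)c(OC)c1
F5 | step 4 | 4-(3,4,5-trimethoxyphenyl)pent-4-enoic acid | OC(=O)CCC(=C)c1cc(OC)c(OC)c(OC)c1
F6 | step 4 | (4S)-4-benzyl-3-[4-(3,4,5-trimethoxyphenyl)pent-4-enoyl]oxazolidin-2-one | C=C(CCC(=O)N1[C@@H](Cc2ccccc2)COC1=O)c1cc(OC)c(OC)c(OC)c1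
F7 | step 4 | (4S)-4-benzyl-3-[(2R)-2-[(S)-(3,4,5-trimethoxyphenyl)(trimethylsilyloxy)methyl]-4-(3,4,5-trimethoxyphenyl)pent-4-enoyl]oxazolidin-2-one | C[Si](C)(C)O[C@H](c1cc(OC)c(OC)c(OC)c1)[C@H](C(=O)N1[C@@H](Cc2ccccc2)COC1=O)CC(=C)c1cc(OC)c(OC)c(OC)c1
F8 | step 4 | (4S)-4-benzyl-3-[(2R)-2-[(S)-hydroxy(3,4,5-trimethoxyphenyl)methyl]-4-(3,4,5-trimethoxyphenyl)pent-4-enoyl]oxazolidin-2-one | O[C@H](c1cc(OC)c(OC)c(OC)c1)[C@H](C(=O)N1[C@@H](Cc2ccccc2)COC1=O)CC(=C)c1cc(OC)c(OC)c(OC)c1
F9 | step 9 | (2S,3S,4R)-3-[(tert-butyldimethylsilyloxy)methyl]-4-[hydroxy(3,4,5-trimethoxyphenyl)methyl]-2-(3,4,5-trimethoxyphenyl)oxolane | OC(c1cc(OC)c(OC)c(OC)c1)[C@H]2CO[C@H](c3cc(OC)c(OC)c(OC)c3)[C@@H]2CO[Si](C)(C)C(C)(C)C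
F10 | step 9 | (2S,3S,4R)-3-[(tert-butyldimethylsilyloxy)methyl]-4-(3,4,5-trimethoxybenzoyl)-2-(3,4,5-trimethoxyphenyl)oxolane | O=C(c1cc(OC)c(OC)c(OC)c1)[C@H]2CO[C@H](c3cc(OC)c(OC)c(OC)c3)[C@@H]2CO[Si](C)(C)C(C)(C)C
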